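**Plan**

- Numbering: C1 ketone, C2=C3 enone of the furanone ring (ring oxygen between C3 and C10), Z-C4=C5 (C15 methyl on C4), C6 ester carbinol, C7, C8 lactone carbinol, C9, C10 quaternary carbon (C14 methyl), C11/C12/C13 α-methylene lactone. Enabling feature: C6 is an allylic carbinol bonded to the sp2 carbon C5 of the Z-C4=C5 alkene on furanone carbon C3 and to lactone carbon C7, so the C5–C6 bond of the ten-membered carbocycle C1–C10 is the retron of an alkenyl iodide adding to an aldehyde.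
- Retrosynthetic cuts, in order: the O6 acyl bond; C11=C13; C5–C6 (opens the ten-membered ring); furanone O–C3 and C2–C3 (cyclodehydration, aldol); lactone O8–C12 and C7–C8 (succinate aldol); C9–C10 (enolate allylation).
- Forward: (S)-lactic acid gives keto aldehyde 11 (C1, C2, C8–C10). An Evans aldol–lactonization builds the γ-lactone (18) and C6 is brought to CH2OTBS (22). Aldol with the Z-iodo enal 26 from propargyl alcohol, oxidation and cyclodehydration close the furanone (31), and oxidation gives aldehyde 32.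
- The Nozaki–Hiyama–Kishi reaction then closes the ten-membered ring (34); α-methylenation and esterification with the epoxy acid finish the synthesis.
- Stereochemistry: C10 from (S)-lactic acid by self-regeneration of the stereocentre; C7 and C8 from (R)-4-benzyloxazolidinone in the syn aldol; C6 from C7 in the ring closure; Z-C4=C5 from anti-carbomagnesiation of propargyl alcohol; the epoxide centre from purchased acid 41.

Key step: step 18

Remark: metal alkoxides, the magnesium chelate of step 5 and borate esters, which give the stated product on aqueous work-up, are not numbered separately.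

**Route**

Step 1
Reactants: 1 (S)-lactic acid, 2 pivalaldehyde
Product: 3 (2S,5S)-2-tert-butyl-5-methyl-1,3-dioxolan-4-one
Conditions: TsOH·H2O (cat.), H2SO4 (cat.), pentane, reflux, Dean–Stark; crystallization (pentane, −78 °C)
Reagents that add atoms: none
Why: Acid-catalysed acetalization with azeotropic removal of water gives the dioxolanone, whose new acetal centre settles under thermodynamic control cis to the methyl group, and the cis isomer is purified by crystallization.

Step 2
Reactants: 3 (2S,5S)-2-tert-butyl-5-methyl-1,3-dioxolan-4-one, 4 allyl bromide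
Product: 6 (2S,5R)-5-allyl-2-tert-butyl-5-methyl-1,3-dioxolan-4-one, via lithium enolate 5 (not isolated)
Conditions: LiN(i-Pr)2 (LDA), THF, −78 °C; allyl bromide, −78 → −30 °C
Reagents that add atoms: none
Why: Enolate alkylation with self-regeneration of the stereocentre: the tert-butyl group on the acetal carbon shields one face of the planar enolate, so allyl bromide enters trans to it and replaces the original C–H bond with retention, which sets C10 as R.

Step 3
Reactants: 6 (2S,5R)-5-allyl-2-tert-butyl-5-methyl-1,3-dioxolan-4-one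
Product: 7 (2R)-2-hydroxy-N-methoxy-N,2-dimethylpent-4-enamide
Conditions: MeNHOMe·HCl, i-PrMgCl, THF, −20 °C; then 6, −20 → 0 °C
Reagents that add atoms: N,O-dimethylhydroxylamine hydrochloride, CNOC.Cl
Why: Weinreb aminolysis: the chloromagnesium amide adds to the activated dioxolanone carbonyl, and ring opening with loss of pivalaldehyde from the hemiacetal frees the tertiary alcohol without touching the quaternary centre.

Step 4
Reactants: 7 (2R)-2-hydroxy-N-methoxy-N,2-dimethylpent-4-enamide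
Product: 8 (2R)-N-methoxy-N,2-dimethyl-2-(triethylsilyloxy)pent-4-enamide
Conditions: TESOTf, 2,6-lutidine, CH2Cl2, −78 → 0 °C
Reagents that add atoms: triethylsilyl triflate, CC[Si](CC)(CC)OS(=O)(=O)C(F)(F)F
Why: Silyl ether formation on the hindered tertiary alcohol with the silyl triflate and a hindered pyridine base.

Step 5
Reactants: 8 (2R)-N-methoxy-N,2-dimethyl-2-(triethylsilyloxy)pent-4-enamide
Product: 9 (3R)-3-methyl-3-(triethylsilyloxy)hex-5-en-2-one
Conditions: MeMgBr, THF, 0 °C → rt; aq. NH4Cl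
Reagents that add atoms: methylmagnesium bromide, C[Mg]Br
Why: Weinreb ketone synthesis: the chelated tetrahedral adduct resists a second addition and collapses to the methyl ketone on aqueous work-up.

Step 6
Reactants: 9 (3R)-3-methyl-3-(triethylsilyloxy)hex-5-en-2-one
Product: 11 (3R)-3-methyl-4-oxo-3-(triethylsilyloxy)pentanal, via ozonide 10 (not isolated)
Conditions: O3, CH2Cl2, −78 °C; PPh3, −78 °C → rt
Reagents that add atoms: ozone, [O-][O+]=O
Why: Ozonolysis with reductive work-up cleaves the only alkene to the C8 aldehyde while the ketone and the silyl ether are inert.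

Step 7
Reactants: 12 (4R)-4-benzyl-1,3-oxazolidin-2-one, 13 methyl 4-chloro-4-oxobutanoate
Product: 15 methyl 4-[(4R)-4-benzyl-2-oxo-1,3-oxazolidin-3-yl]-4-oxobutanoate, via N-lithio oxazolidinone 14 (not isolated)
Conditions: n-BuLi, THF, −78 °C; 13, −78 → 0 °C
Reagents that add atoms: none
Why: N-Acylation of the lithiated oxazolidinone by the acid chloride (imide formation), the methyl ester being untouched at low temperature.

Step 8
Reactants: 15 methyl 4-[(4R)-4-benzyl-2-oxo-1,3-oxazolidin-3-yl]-4-oxobutanoate, 11 (3R)-3-methyl-4-oxo-3-(triethylsilyloxy)pentanal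
Product: 18 (4R)-4-benzyl-3-{[(2S,3R)-2-[(2R)-2-methyl-3-oxo-2-(triethylsilyloxy)butyl]-5-oxooxolan-3-yl]carbonyl}-1,3-oxazolidin-2-one, via boron enolate 16 (not isolated), via aldol adduct 17 (not isolated)
Conditions: n-Bu2BOTf, i-Pr2NEt, CH2Cl2, −78 → 0 °C; then 11, −78 → 0 °C; pH 7 buffer, MeOH, H2O2, 0 °C; PPTS (cat.), CH2Cl2, rt
Reagents that add atoms: none
Why: Evans syn aldol reaction: the Z boron enolate of the imide adds to the aldehyde (chemoselectively over the hindered ketone) through a Zimmerman–Traxler chair in which the benzyl group of the (R)-auxiliary blocks one enolate face, which sets C7 and C8 (3R,4S in 17), and the γ-hydroxy ester then lactonizes to the trans-disubstituted γ-lactone.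

Step 9
Reactants: 18 (4R)-4-benzyl-3-{[(2S,3R)-2-[(2R)-2-methyl-3-oxo-2-(triethylsilyloxy)butyl]-5-oxooxolan-3-yl]carbonyl}-1,3-oxazolidin-2-one
Product: 20 (2S,3R)-2-[(2R)-2-methyl-3-oxo-2-(triethylsilyloxy)butyl]-5-oxooxolane-3-carboxylic acid, via peroxy acid 19 (not isolated)
Conditions: LiOH, H2O2, THF/H2O, 0 °C; Na2SO3; HCl (1 M) to pH 3
Reagents that add atoms: hydrogen peroxide, OO
Why: Hydroperoxide cleavage of the N-acyloxazolidinone: the hydroperoxide anion attacks the exocyclic imide carbonyl selectively, sulfite reduces the peroxy acid, and any lactone opened by hydroxide should reclose on acidification.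

Step 10
Reactants: 20 (2S,3R)-2-[(2R)-2-methyl-3-oxo-2-(triethylsilyloxy)butyl]-5-oxooxolane-3-carboxylic acid
Product: 21 (4S,5S)-4-(hydroxymethyl)-5-[(2R)-2-methyl-3-oxo-2-(triethylsilyloxy)butyl]oxolan-2-one
Conditions: BH3·SMe2 (1.2 equiv), THF, −10 → 0 °C; MeOH
Reagents that add atoms: none
Why: Chemoselective borane reduction: the carboxylic acid is reduced through its acyloxyborane faster than the hindered α-quaternary ketone or the lactone, so a small excess at low temperature should give the primary alcohol.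

Step 11
Reactants: 21 (4S,5S)-4-(hydroxymethyl)-5-[(2R)-2-methyl-3-oxo-2-(triethylsilyloxy)butyl]oxolan-2-one
Product: 22 (4S,5S)-4-[(tert-butyldimethylsilyloxy)methyl]-5-[(2R)-2-methyl-3-oxo-2-(triethylsilyloxy)butyl]oxolan-2-one
Conditions: TBSCl, imidazole, CH2Cl2, 0 °C → rt
Reagents that add atoms: tert-butyldimethylsilyl chloride, CC(C)(C)[Si](C)(C)Cl
Why: Silyl ether formation on the primary alcohol under mild imidazole conditions, which avoids base-induced migration of the lactone to O6.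

Step 12
Reactants: 23 propargyl alcohol
Product: 25 (2Z)-3-iodo-2-methylprop-2-en-1-ol, via alkenylmagnesium alkoxide 24 (not isolated)
Conditions: MeMgBr, CuI (10 mol %), THF, −10 °C → rt; I2, −10 °C → rt
Reagents that add atoms: methylmagnesium bromide, C[Mg]Br; iodine, [I][I]
Why: Copper-catalysed anti-carbomagnesiation of the propargylic alkoxide puts methyl on C4 and magnesium on C5 cis to the CH2O group in a five-membered chelate, and iodinolysis with retention gives the Z-iodoalkene.

Step 13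
Reactants: 25 (2Z)-3-iodo-2-methylprop-2-en-1-ol
Product: 26 (2Z)-3-iodo-2-methylprop-2-enal
Conditions: MnO2, CH2Cl2, rt, dark; used at once
Reagents that add atoms: none
Why: Allylic alcohol oxidation with MnO2 under neutral conditions that should preserve the Z geometry.

Step 14
Reactants: 22 (4S,5S)-4-[(tert-butyldimethylsilyloxy)methyl]-5-[(2R)-2-methyl-3-oxo-2-(triethylsilyloxy)butyl]oxolan-2-one, 26 (2Z)-3-iodo-2-methylprop-2-enal
Product: 28 (4S,5S)-4-[(tert-butyldimethylsilyloxy)methyl]-5-[(2R,6Z)-5-hydroxy-7-iodo-2,6-dimethyl-3-oxo-2-(triethylsilyloxy)hept-6-en-1-yl]oxolan-2-one, via lithium enolate 27 (not isolated)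
Conditions: LiN(i-Pr)2 (1.05 equiv), THF, −78 °C; 26, −78 °C; AcOH, −78 °C
Reagents that add atoms: none
Why: Directed aldol addition: kinetic deprotonation occurs at the ketone methyl group, which is more acidic than the lactone α-CH2 and the only enolizable ketone position, and the enolate adds 1,2 to the enal at −78 °C, the new carbinol centre being of no consequence because it is oxidized next.

Step 15
Reactants: 28 (4S,5S)-4-[(tert-butyldimethylsilyloxy)methyl]-5-[(2R,6Z)-5-hydroxy-7-iodo-2,6-dimethyl-3-oxo-2-(triethylsilyloxy)hept-6-en-1-yl]oxolan-2-one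
Product: 29 (4S,5S)-4-[(tert-butyldimethylsilyloxy)methyl]-5-[(2R,6Z)-7-iodo-2,6-dimethyl-3,5-dioxo-2-(triethylsilyloxy)hept-6-en-1-yl]oxolan-2-one
Conditions: Dess–Martin periodinane, CH2Cl2, 0 °C → rt
Reagents that add atoms: none
Why: Dess–Martin oxidation of the β-hydroxy ketone to the 1,3-diketone under mild, non-basic conditions.

Step 16
Reactants: 29 (4S,5S)-4-[(tert-butyldimethylsilyloxy)methyl]-5-[(2R,6Z)-7-iodo-2,6-dimethyl-3,5-dioxo-2-(triethylsilyloxy)hept-6-en-1-yl]oxolan-2-one
Product: 31 (4S,5S)-4-(hydroxymethyl)-5-({(2R)-5-[(1Z)-1-iodoprop-1-en-2-yl]-2-methyl-3-oxo-2,3-dihydrofuran-2-yl}methyl)oxolan-2-one, via hydroxy diketone 30 (not isolated)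
Conditions: aq. HF (48 %), MeCN, 0 °C → rt; TsOH·H2O (cat.), CH2Cl2, rt, dark
Reagents that add atoms: none
Why: Acid cleavage of both silyl ethers is followed by addition of the tertiary C10 hydroxyl to the C3 carbonyl of the enolized 1,3-diketone (5-exo-trig) and dehydration, a cyclodehydration to the 3(2H)-furanone in which no bond to C10 is broken.

Step 17
Reactants: 31 (4S,5S)-4-(hydroxymethyl)-5-({(2R)-5-[(1Z)-1-iodoprop-1-en-2-yl]-2-methyl-3-oxo-2,3-dihydrofuran-2-yl}methyl)oxolan-2-one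
Product: 32 (2S,3R)-2-({(2R)-5-[(1Z)-1-iodoprop-1-en-2-yl]-2-methyl-3-oxo-2,3-dihydrofuran-2-yl}methyl)-5-oxooxolane-3-carbaldehyde
Conditions: Dess–Martin periodinane, CH2Cl2, 0 °C → rt; used at once
Reagents that add atoms: none
Why: Dess–Martin oxidation of the primary alcohol under non-basic conditions that should avoid β-elimination of the lactone oxygen and epimerization at C7.

Step 18
Reactants: 32 (2S,3R)-2-({(2R)-5-[(1Z)-1-iodoprop-1-en-2-yl]-2-methyl-3-oxo-2,3-dihydrofuran-2-yl}methyl)-5-oxooxolane-3-carbaldehyde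
Product: 34 (4Z,6R,7S,8S,10R)-6-hydroxy-1-oxo-3,10-epoxy-13-norgermacra-2,4-dien-12,8-olide, via alkenylchromium dichloride 33 (not isolated)
Conditions: CrCl2 (10 equiv), NiCl2 (cat.), degassed DMSO, rt, slow addition of 32, 0.002 M
Reagents that add atoms: none
Why: Zerovalent nickel, formed in situ from NiCl2 and CrCl2, inserts into the C5–I bond and transmetalation to trivalent chromium gives alkenylchromium 33 with retention of the Z geometry, which adds to the C6 aldehyde, two CrCl2 being consumed per C–I bond. The closest known reaction type is the Nozaki–Hiyama–Kishi macrocyclization of iodoalkenyl aldehydes to medium-ring and large-ring allylic alcohols. The ten-membered carbocycle C1–C10 closes in a 10-exo-trig mode, the aldehyde oxygen staying outside the ring as the chromium alkoxide. The new C6 centre is controlled by the neighbouring C7 centre of the trans-lactone: with the carbonyl oxygen turned outward (anti to C7–C8, eclipsing C7–H), C5 should reach the aldehyde face anti to the lactone methylene C11, which leads to 6R with H6 anti to H7. The step needs chemoselectivity for the aldehyde over the furanone ketone and the lactone, which the organochromium reagent provides; retention of the Z alkene, which holds C5 on the side of the C9 tether; and cyclization in preference to oligomerization, which high dilution and the rigid furanone–alkene unit favour, while the neutral conditions spare the elimination-prone aldehyde.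

Step 19
Reactants: 34 (4Z,6R,7S,8S,10R)-6-hydroxy-1-oxo-3,10-epoxy-13-norgermacra-2,4-dien-12,8-olide
Product: 35 (4Z,6R,7R,8S,10R)-1-oxo-6-(triethylsilyloxy)-3,10-epoxy-13-norgermacra-2,4-dien-12,8-olide
Conditions: TESOTf, 2,6-lutidine, CH2Cl2, −78 °C
Reagents that add atoms: triethylsilyl triflate, CC[Si](CC)(CC)OS(=O)(=O)C(F)(F)F
Why: Silyl ether formation at low temperature protects O6 before any strong base is used, which blocks migration of the lactone from O8 to O6.

Step 20
Reactants: 35 (4Z,6R,7R,8S,10R)-1-oxo-6-(triethylsilyloxy)-3,10-epoxy-13-norgermacra-2,4-dien-12,8-olide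
Product: 39 (4Z,6R,7R,8S,10R)-1-oxo-6-(triethylsilyloxy)-3,10-epoxygermacra-2,4,11(13)-trien-12,8-olide, via lithium enolate 36 (not isolated), via Mannich base 37 (not isolated), via methiodide 38 (not isolated)
Conditions: LiN(SiMe3)2, THF, −78 °C; CH2=NMe2+ I−, −78 → 0 °C; MeI, CH2Cl2/MeOH, rt; aq. NaHCO3, CH2Cl2, rt
Reagents that add atoms: N,N-dimethylmethyleneiminium iodide (Eschenmoser's salt), C=[N+](C)C.[I-]
Why: α-Methylenation by Mannich reaction of the lactone lithium enolate (the only enolizable position) with Eschenmoser's salt, N-methylation and Hofmann-type β-elimination of trimethylamine.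

Step 21
Reactants: 39 (4Z,6R,7R,8S,10R)-1-oxo-6-(triethylsilyloxy)-3,10-epoxygermacra-2,4,11(13)-trien-12,8-olide
Product: 40 (4Z,6R,7S,8S,10R)-6-hydroxy-1-oxo-3,10-epoxygermacra-2,4,11(13)-trien-12,8-olide
Conditions: HF·pyridine, pyridine, THF, 0 °C → rt
Reagents that add atoms: none
Why: Fluoride-mediated desilylation under buffered, weakly acidic conditions that should leave the α-methylene lactone and the furanone intact.

Step 22
Reactants: 40 (4Z,6R,7S,8S,10R)-6-hydroxy-1-oxo-3,10-epoxygermacra-2,4,11(13)-trien-12,8-olide, 41 (2S)-2-methyloxirane-2-carboxylic acid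
Product: 43 (4Z,6R,7R,8S,10R)-1-oxo-3,10-epoxygermacra-2,4,11(13)-trien-12,8-olid-6-yl (2S)-2-methyloxirane-2-carboxylate, via mixed anhydride 42 (not isolated)
Conditions: 41, 2,4,6-Cl3C6H2COCl, Et3N, THF, 0 °C → rt; then 40, DMAP, toluene, rt
Reagents that add atoms: none
Why: Yamaguchi esterification: DMAP attacks the mixed anhydride at the less hindered aliphatic carbonyl and the acylpyridinium acylates O6 with retention at C6, the epoxide centre coming unchanged from acid 41.

**Compound list**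

1 | (S)-lactic acid | C[C@H](O)C(=O)O | starting material
2 | pivalaldehyde | CC(C)(C)C=O | starting material
3 | (2S,5S)-2-tert-butyl-5-methyl-1,3-dioxolan-4-one | C[C@@H]1O[C@H](C(C)(C)C)OC1=O | intermediate
4 | allyl bromide | C=CCBr | starting material
5 | lithium (2S)-2-tert-butyl-5-methyl-1,3-dioxol-4-olate (enolate of 3) | CC1=C(O[Li])O[C@@H](C(C)(C)C)O1 | intermediate
6 | (2S,5R)-5-allyl-2-tert-butyl-5-methyl-1,3-dioxolan-4-one | C[C@]1(CC=C)O[C@H](C(C)(C)C)OC1=O | intermediate
7 | (2R)-2-hydroxy-N-methoxy-N,2-dimethylpent-4-enamide | C=CC[C@@](C)(O)C(=O)N(C)OC | intermediate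
8 | (2R)-N-methoxy-N,2-dimethyl-2-(triethylsilyloxy)pent-4-enamide | C=CC[C@@](C)(O[Si](CC)(CC)CC)C(=O)N(C)OC | intermediate
9 | (3R)-3-methyl-3-(triethylsilyloxy)hex-5-en-2-one | C=CC[C@@](C)(O[Si](CC)(CC)CC)C(C)=O | intermediate
10 | (3R)-3-methyl-4-(1,2,4-trioxolan-3-yl)-3-(triethylsilyloxy)butan-2-one (ozonide of 9, mixture at the trioxolane carbon) | CC(=O)[C@@](C)(CC1OCOO1)O[Si](CC)(CC)CC | intermediate
11 | (3R)-3-methyl-4-oxo-3-(triethylsilyloxy)pentanal | O=CC[C@@](C)(O[Si](CC)(CC)CC)C(C)=O | intermediate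
12 | (4R)-4-benzyl-1,3-oxazolidin-2-one | O=C1N[C@H](Cc2ccccc2)CO1 | starting material
13 | methyl 4-chloro-4-oxobutanoate | COC(=O)CCC(Cl)=O | starting material
14 | lithium (4R)-4-benzyl-2-oxo-1,3-oxazolidin-3-ide (N-lithio derivative of 12) | [Li]N1[C@H](Cc2ccccc2)COC1=O | intermediate
15 | methyl 4-[(4R)-4-benzyl-2-oxo-1,3-oxazolidin-3-yl]-4-oxobutanoate | COC(=O)CCC(=O)N1[C@H](Cc2ccccc2)COC1=O | intermediate
16 | (Z)-dibutylboron enolate of 15 | COC(=O)C/C=C(\OB(CCCC)CCCC)N1[C@H](Cc2ccccc2)COC1=O | intermediate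
17 | methyl (3R,4S,6R)-3-{[(4R)-4-benzyl-2-oxo-1,3-oxazolidin-3-yl]carbonyl}-4-hydroxy-6-methyl-7-oxo-6-(triethylsilyloxy)octanoate | COC(=O)C[C@H]([C@@H](O)C[C@@](C)(O[Si](CC)(CC)CC)C(C)=O)C(=O)N1[C@H](Cc2ccccc2)COC1=O | intermediate
18 | (4R)-4-benzyl-3-{[(2S,3R)-2-[(2R)-2-methyl-3-oxo-2-(triethylsilyloxy)butyl]-5-oxooxolan-3-yl]carbonyl}-1,3-oxazolidin-2-one | O=C1C[C@@H](C(=O)N2[C@H](Cc3ccccc3)COC2=O)[C@H](C[C@@](C)(O[Si](CC)(CC)CC)C(C)=O)O1 | intermediate
19 | (2S,3R)-2-[(2R)-2-methyl-3-oxo-2-(triethylsilyloxy)butyl]-5-oxooxolane-3-carboperoxoic acid | O=C1C[C@@H](C(=O)OO)[C@H](C[C@@](C)(O[Si](CC)(CC)CC)C(C)=O)O1 | intermediate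
20 | (2S,3R)-2-[(2R)-2-methyl-3-oxo-2-(triethylsilyloxy)butyl]-5-oxooxolane-3-carboxylic acid | O=C1C[C@@H](C(=O)O)[C@H](C[C@@](C)(O[Si](CC)(CC)CC)C(C)=O)O1 | intermediate
21 | (4S,5S)-4-(hydroxymethyl)-5-[(2R)-2-methyl-3-oxo-2-(triethylsilyloxy)butyl]oxolan-2-one | O=C1C[C@@H](CO)[C@H](C[C@@](C)(O[Si](CC)(CC)CC)C(C)=O)O1 | intermediate
22 | (4S,5S)-4-[(tert-butyldimethylsilyloxy)methyl]-5-[(2R)-2-methyl-3-oxo-2-(triethylsilyloxy)butyl]oxolan-2-one | O=C1C[C@@H](CO[Si](C)(C)C(C)(C)C)[C@H](C[C@@](C)(O[Si](CC)(CC)CC)C(C)=O)O1 | intermediate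
23 | propargyl alcohol | C#CCO | starting material
24 | bromomagnesium (2Z)-3-(bromomagnesio)-2-methylprop-2-en-1-olate | Br[Mg]OC/C(C)=C\[Mg]Br | intermediate
25 | (2Z)-3-iodo-2-methylprop-2-en-1-ol | OC/C(C)=C\I | intermediate
26 | (2Z)-3-iodo-2-methylprop-2-enal | O=C/C(C)=C\I | intermediate
27 | lithium enolate of 22 (C2=C1–OLi) | [Li]OC(=C)[C@](C)(O[Si](CC)(CC)CC)C[C@@H]1OC(=O)C[C@H]1CO[Si](C)(C)C(C)(C)C | intermediate
28 | (4S,5S)-4-[(tert-butyldimethylsilyloxy)methyl]-5-[(2R,6Z)-5-hydroxy-7-iodo-2,6-dimethyl-3-oxo-2-(triethylsilyloxy)hept-6-en-1-yl]oxolan-2-one (both carbinol epimers) | I/C=C(C)\C(O)CC(=O)[C@](C)(O[Si](CC)(CC)CC)C[C@@H]1OC(=O)C[C@H]1CO[Si](C)(C)C(C)(C)C | intermediate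
29 | (4S,5S)-4-[(tert-butyldimethylsilyloxy)methyl]-5-[(2R,6Z)-7-iodo-2,6-dimethyl-3,5-dioxo-2-(triethylsilyloxy)hept-6-en-1-yl]oxolan-2-one | I/C=C(C)\C(=O)CC(=O)[C@](C)(O[Si](CC)(CC)CC)C[C@@H]1OC(=O)C[C@H]1CO[Si](C)(C)C(C)(C)C | intermediate
30 | (4S,5S)-5-[(2R,6Z)-2-hydroxy-7-iodo-2,6-dimethyl-3,5-dioxohept-6-en-1-yl]-4-(hydroxymethyl)oxolan-2-one | I/C=C(C)\C(=O)CC(=O)[C@](C)(O)C[C@@H]1OC(=O)C[C@H]1CO | intermediate
31 | (4S,5S)-4-(hydroxymethyl)-5-({(2R)-5-[(1Z)-1-iodoprop-1-en-2-yl]-2-methyl-3-oxo-2,3-dihydrofuran-2-yl}methyl)oxolan-2-one | C1C(=O)O[C@@H](C[C@@]2(C)OC(=CC2=O)/C(C)=C\I)[C@@H]1CO | intermediate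
32 | (2S,3R)-2-({(2R)-5-[(1Z)-1-iodoprop-1-en-2-yl]-2-methyl-3-oxo-2,3-dihydrofuran-2-yl}methyl)-5-oxooxolane-3-carbaldehyde | C1C(=O)O[C@@H](C[C@@]2(C)OC(=CC2=O)/C(C)=C\I)[C@@H]1C=O | intermediate
33 | {(1Z)-2-[(2R)-2-{[(2S,3R)-3-formyl-5-oxooxolan-2-yl]methyl}-2-methyl-3-oxo-2,3-dihydrofuran-5-yl]prop-1-en-1-yl}chromium dichloride | C1C(=O)O[C@@H](C[C@@]2(C)OC(=CC2=O)/C(C)=C\[Cr](Cl)Cl)[C@@H]1C=O | intermediate
34 | (4Z,6R,7S,8S,10R)-6-hydroxy-1-oxo-3,10-epoxy-13-norgermacra-2,4-dien-12,8-olide | C1C(=O)O[C@H]2C[C@@]3(C)OC(=CC3=O)/C(C)=C\[C@@H](O)[C@H]12 | intermediate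
35 | (4Z,6R,7R,8S,10R)-1-oxo-6-(triethylsilyloxy)-3,10-epoxy-13-norgermacra-2,4-dien-12,8-olide | C1C(=O)O[C@H]2C[C@@]3(C)OC(=CC3=O)/C(C)=C\[C@@H](O[Si](CC)(CC)CC)[C@H]12 | intermediate
36 | lithium enolate of 35 (C11=C12–OLi) | C1=C(O[Li])O[C@H]2C[C@@]3(C)OC(=CC3=O)/C(C)=C\[C@@H](O[Si](CC)(CC)CC)[C@H]12 | intermediate
37 | (4Z,6R,7R,8S,10R)-13-(dimethylamino)-1-oxo-6-(triethylsilyloxy)-3,10-epoxygermacra-2,4-dien-12,8-olide (C11 epimers) | CN(C)CC1C(=O)O[C@H]2C[C@@]3(C)OC(=CC3=O)/C(C)=C\[C@@H](O[Si](CC)(CC)CC)[C@H]12 | intermediate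
38 | trimethylammonium iodide derived from 37 (N-methyl quaternary salt) | C[N+](C)(C)CC1C(=O)O[C@H]2C[C@@]3(C)OC(=CC3=O)/C(C)=C\[C@@H](O[Si](CC)(CC)CC)[C@H]12.[I-] | intermediate
39 | (4Z,6R,7R,8S,10R)-1-oxo-6-(triethylsilyloxy)-3,10-epoxygermacra-2,4,11(13)-trien-12,8-olide | C=C1C(=O)O[C@H]2C[C@@]3(C)OC(=CC3=O)/C(C)=C\[C@@H](O[Si](CC)(CC)CC)[C@H]12 | intermediate
40 | (4Z,6R,7S,8S,10R)-6-hydroxy-1-oxo-3,10-epoxygermacra-2,4,11(13)-trien-12,8-olide | C=C1C(=O)O[C@H]2C[C@@]3(C)OC(=CC3=O)/C(C)=C\[C@@H](O)[C@H]12 | intermediate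
41 | (2S)-2-methyloxirane-2-carboxylic acid | OC(=O)[C@]1(C)CO1 | starting material
42 | (2S)-2-methyloxirane-2-carboxylic 2,4,6-trichlorobenzoic anhydride | O=C(OC(=O)c1c(Cl)cc(Cl)cc1Cl)[C@]1(C)CO1 | intermediate
43 | (4Z,6R,7R,8S,10R)-1-oxo-3,10-epoxygermacra-2,4,11(13)-trien-12,8-olid-6-yl (2S)-2-methyloxirane-2-carboxylate (CNP0321429.1) | C=C1C(=O)O[C@H]2C[C@@]3(C)OC(=CC3=O)/C(C)=C\[C@@H](OC(=O)[C@]3(C)CO3)[C@H]12 | target

**Step count and risks**

Total step count: 22. Longest linear sequence: 19 steps (steps 1–6, 8–11 and 14–22).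

The three steps most likely to fail:

Step 18. What may go wrong: the alkenylchromium attacks the other face of the aldehyde in the ring-closing transition state, so that C6 is formed mainly with the S configuration. The fallback sets out from 32 and fixes C6 by SN2 inversion instead of by the addition. The cyclization is run as before and its 6S product, (4Z,6S,7S,8S,10R)-6-hydroxy-1-oxo-3,10-epoxy-13-norgermacra-2,4-dien-12,8-olide F1, is taken on. A Mitsunobu reaction with chloroacetic acid (PPh3, DIAD, toluene, 0 °C) should invert C6 and give (4Z,6R,7R,8S,10R)-1-oxo-3,10-epoxy-13-norgermacra-2,4-dien-12,8-olid-6-yl chloroacetate F2. Removal of the chloroacetate with thiourea and NaHCO3 in ethanol comes back to the route at 34.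

Step 14. What may go wrong: proton transfer from the lactone α-position to the ketone enolate, and retro-aldol cleavage or Z to E isomerization of the labile iodo enal under strongly basic conditions, so that little aldol adduct forms. The fallback sets out from 26 and 22 and replaces aldol plus oxidation by a crossed Claisen acylation. Pinnick oxidation of 26 (NaClO2, NaH2PO4, 2-methylbut-2-ene, t-BuOH/H2O) should give (2Z)-3-iodo-2-methylprop-2-enoic acid F3. Activation with pentafluorophenol and DCC in CH2Cl2 gives pentafluorophenyl (2Z)-3-iodo-2-methylprop-2-enoate F4. Ketone 22 is then C-acylated with this ester under soft enolization (MgBr2·OEt2, i-Pr2NEt, CH2Cl2, rt), which gives the diketone directly and comes back to the route at 29, without the lithium amide and without step 15.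

Step 20. What may go wrong: slow capture of the hindered lactone enolate by the iminium salt and loss of the amine by retro-Mannich reaction during quaternization. The fallback sets out from 35 and uses aldol addition and dehydration in place of Mannich reaction and Hofmann elimination. Enolate 36 is trapped at −78 °C with monomeric formaldehyde (from cracked paraformaldehyde) to give (4Z,6R,7R,8S,10R)-13-hydroxy-1-oxo-6-(triethylsilyloxy)-3,10-epoxygermacra-2,4-dien-12,8-olide F5. Mesylation (MsCl, Et3N, CH2Cl2, 0 °C) gives (4Z,6R,7R,8S,10R)-13-(methanesulfonyloxy)-1-oxo-6-(triethylsilyloxy)-3,10-epoxygermacra-2,4-dien-12,8-olide F6, and elimination with DBU comes back to the route at 39.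

**Further compounds**

F1 | step 18 | (4Z,6S,7S,8S,10R)-6-hydroxy-1-oxo-3,10-epoxy-13-norgermacra-2,4-dien-12,8-olide | C1C(=O)O[C@H]2C[C@@]3(C)OC(=CC3=O)/C(C)=C\[C@H](O)[C@H]12
F2 | step 18 | (4Z,6R,7R,8S,10R)-1-oxo-3,10-epoxy-13-norgermacra-2,4-dien-12,8-olid-6-yl chloroacetate | C1C(=O)O[C@H]2C[C@@]3(C)OC(=CC3=O)/C(C)=C\[C@@H](OC(=O)CCl)[C@H]12
F3 | step 14 | (2Z)-3-iodo-2-methylprop-2-enoic acid | OC(=O)/C(C)=C\I
F4 | step 14 | pentafluorophenyl (2Z)-3-iodo-2-methylprop-2-enoate | O=C(Oc1c(F)c(F)c(F)c(F)c1F)/C(C)=C\I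
F5 | step 20 | (4Z,6R,7R,8S,10R)-13-hydroxy-1-oxo-6-(triethylsilyloxy)-3,10-epoxygermacra-2,4-dien-12,8-olide (C11 epimers) | OCC1C(=O)O[C@H]2C[C@@]3(C)OC(=CC3=O)/C(C)=C\[C@@H](O[Si](CC)(CC)CC)[C@H]12
F6 | step 20 | (4Z,6R,7R,8S,10R)-13-(methanesulfonyloxy)-1-oxo-6-(triethylsilyloxy)-3,10-epoxygermacra-2,4-dien-12,8-olide (C11 epimers) | CS(=O)(=O)OCC1C(=O)O[C@H]2C[C@@]3(C)OC(=CC3=O)/C(C)=C\[C@@H](O[Si](CC)(CC)CC)[C@H]12
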